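**Retrosynthetic overview**
1. Evelynin ⇒ 1-(3,4-dimethoxyphenyl)-3-(2,4,6-trimethoxyphenyl)propan-1-one. The para-quinone is made last by forming two C–O bonds on ring B: oxygenation of a free ring C–H and water-for-methoxy exchange at the carbon para to it. The two free CH positions of the 2,4,6-trimethoxyphenyl ring are equivalent, so only one para-quinone can form.
2. That dihydrochalcone ⇒ 3,4-dimethoxyacetophenone + 2,4,6-trimethoxybenzyl alcohol, joined at the CH2–CH2 bond by hydrogen-borrowing α-alkylation.
3. No ring is built. Ring A (3,4-dimethoxyphenyl) is bought and carried through unchanged; ring B is bought as the trimethoxyarene and becomes the quinone in the final step.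

**Assumptions**
- The target has no stereocentre and no stereogenic double bond, so there is no configuration to set or preserve.
- The route has only two steps, so the closing risk ranking covers both of them.

**Step 1**
Reactants: 1 3,4-dimethoxyacetophenone (1.0 equiv); 2 2,4,6-trimethoxybenzyl alcohol (1.1 equiv)
Product: 5 1-(3,4-dimethoxyphenyl)-3-(2,4,6-trimethoxyphenyl)propan-1-one, via 2,4,6-trimethoxybenzaldehyde 3 (not isolated), via E-chalcone 4 (not isolated)
Conditions: [Cp*IrCl2]2 (1 mol%), KOH (20 mol%), toluene, 110 °C, 16 h, argon, closed vessel
Reagents that add atoms: none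
Why: Hydrogen-borrowing (hydrogen autotransfer) α-alkylation of a methyl ketone with a primary benzylic alcohol, in which the trivalent iridium catalyst dehydrogenates 2 to aldehyde 3, KOH-mediated Claisen–Schmidt condensation with 1 gives chalcone 4, and the iridium hydride returns the hydrogen by conjugate reduction, so water is the only by-product and no stereocentre is formed.

**Step 2**
Reactants: 5 1-(3,4-dimethoxyphenyl)-3-(2,4,6-trimethoxyphenyl)propan-1-one
Product: 7 evelynin (2-[3-(3,4-dimethoxyphenyl)-3-oxopropyl]-3,5-dimethoxycyclohexa-2,5-diene-1,4-dione), via phenol 6 (not isolated)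
Conditions: tris(2,4-dibromophenyl)amine (10 mol%), LiClO4 (0.1 M), MeCN/H2O 9:1, 5 at 0.02 M, divided cell (Nafion membrane), graphite-felt anode held at +1.55 V vs SCE, Pt cathode, 4.2–4.5 F per mol, 20 °C, dark
Reagents that add atoms: water, O
Why: Proposed new method: a potential-gated, triarylaminium-mediated anodic C–H hydroxylation/demethylative quinone formation, in which the electrogenerated aminium radical cation (about +1.5 V vs SCE) oxidises only the 2,4,6-trimethoxyphenyl ring B of 5 (estimated +1.4 V; the acyl-deactivated ring A, estimated +1.7 V or higher, and the finished quinone are out of reach), water adds to the ring-B radical cation at one of the two equivalent free CH positions (a site too hindered for biaryl coupling, while the benzylic C–H bonds flanked by two ortho methoxy groups are poorly aligned for side-chain deprotonation), two further electron/proton losses give phenol 6, and 6 (estimated +1.0 V) is oxidised at once to a phenoxonium ion that takes up water at the para methoxy-bearing carbon and expels methanol to give the para-quinone; the closest known reaction types are triarylamine-mediated indirect anodic oxidations (ether cleavage, benzylic oxidation) and the oxidative demethylation of para-methoxyphenols and para-dimethoxyarenes to quinones with (NH4)2Ce(NO3)6 or by direct electrolysis, and what has not been shown is a redox mediator driving the whole four-electron C–H oxygenation/demethylation cascade selectively in the presence of a second electron-rich arene; no stereocentre is involved.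

**Compound list**
1 | 3,4-dimethoxyacetophenone | CC(=O)c1ccc(OC)c(OC)c1 | starting material
2 | 2,4,6-trimethoxybenzyl alcohol | COc1cc(OC)c(CO)c(OC)c1 | starting material
3 | 2,4,6-trimethoxybenzaldehyde | COc1cc(OC)c(C=O)c(OC)c1 | intermediate
4 | (E)-1-(3,4-dimethoxyphenyl)-3-(2,4,6-trimethoxyphenyl)prop-2-en-1-one | COc1cc(OC)c(/C=C/C(=O)c2ccc(OC)c(OC)c2)c(OC)c1 | intermediate
5 | 1-(3,4-dimethoxyphenyl)-3-(2,4,6-trimethoxyphenyl)propan-1-one | COc1cc(OC)c(CCC(=O)c2ccc(OC)c(OC)c2)c(OC)c1 | intermediate
6 | 1-(3,4-dimethoxyphenyl)-3-(3-hydroxy-2,4,6-trimethoxyphenyl)propan-1-one | COc1cc(OC)c(CCC(=O)c2ccc(OC)c(OC)c2)c(OC)c1O | intermediate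
7 | evelynin, 2-[3-(3,4-dimethoxyphenyl)-3-oxopropyl]-3,5-dimethoxycyclohexa-2,5-diene-1,4-dione (achiral) | COC1=CC(=O)C(CCC(=O)c2ccc(OC)c(OC)c2)=C(OC)C1=O | target

**Total step count:** 2
**Longest linear sequence:** 2

**Steps most likely to fail (most risky first)**

Step 2 (the proposed new method). The likely failures are side-chain (benzylic) oxidation of the radical cation, attack of water ortho instead of para in the phenoxonium stage (ortho-quinone), or stalling at phenol 6. The fallback uses known chemistry and sets out from 5. Phthaloyl peroxide (1.3 equiv) in hexafluoroisopropanol at 23 °C hydroxylates the free CH of ring B as its ester (arene C–H hydroxylation with a cyclic diacyl peroxide; ring A is deactivated by the ketone), giving the aryl hydrogen phthalate 2-({3-[3-(3,4-dimethoxyphenyl)-3-oxopropyl]-2,4,6-trimethoxyphenoxy}carbonyl)benzoic acid F1. Aqueous NaHCO3 in THF at 40 °C under argon cleaves the ester to phenol 6, which is here isolated. (NH4)2Ce(NO3)6 (2.2 equiv) in MeCN/H2O at 0 °C then converts 6 into the quinone by the standard oxidative demethylation of a para-methoxyphenol. The fallback comes back to the route at 7.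

Step 1. The likely failures are stalling at chalcone 4 because the electron-rich enone is a poor hydride acceptor, or over-reduction of 5 to the alcohol by transfer hydrogenation. The fallback sets out from 1 and replaces hydrogen autotransfer by a stepwise condensation and external hydrogenation. Claisen–Schmidt condensation of 1 with purchased 2,4,6-trimethoxybenzaldehyde 3 (KOH, EtOH, 25 °C) gives chalcone 4, collected by filtration. Hydrogenation of the C=C bond only (H2 1 atm, 5% Pd/C, Ph2S 1 mol% as catalyst poison, EtOAc, 25 °C) gives the saturated ketone. The fallback comes back to the route at 5 and makes no compound outside the list (F0).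

**Further compounds**
F0 | step 1 | none | none
F1 | step 2 | 2-({3-[3-(3,4-dimethoxyphenyl)-3-oxopropyl]-2,4,6-trimethoxyphenoxy}carbonyl)benzoic acid | COc1cc(OC)c(CCC(=O)c2ccc(OC)c(OC)c2)c(OC)c1OC(=O)c1ccccc1C(=O)O
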